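**Retrosynthetic overview**
1. Target 28 ⇐ silyl ether 27 ⇐ β-1,2-epoxide 25 by anti opening with HCl at allylic C2 ⇐ trans-1,2-diol 24 by Mitsunobu closure. C2 is inverted twice, so the chloride ends where the sugar C2–O stood.
2. C3=C4 ⇐ trans-3,4-diol 21 (Garegg–Samuelsson) ⇐ trans-acetonide 20/18. The O6 and O7 benzoates are put on after the ring exists.
3. The only ring (carbocycle C1–C6) ⇐ the C1–C6 bond, by SmI2 ketone–aldehyde pinacol coupling of keto-aldehyde 17. The strategy rests on C1 (quaternary C–OH carrying C7) and C6 (CH–O) being adjacent, cis carbinol carbons of the six-membered ring, with ring carbons C1–C6 equal to C1–C6 of D-gluconic acid.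
4. 17 ⇐ D-glucono-1,5-lactone 1: 3,4:5,6-diacetonide ester, Weinreb amide, O2-PMB, O5/O6 silylation, C7 added to C1 as PMBOCH2Li, C6 oxidised to the aldehyde.

Key step: step 10

**Conventions and remarks**
- Numbering: target numbering is used throughout. C1 is the quaternary carbinol (the gluconic acid C1), C2–C6 are the gluconic acid C2–C6, and C7 is the appended CH2O carbon. In the hept-2-ulose names of 15–17, locant n+1 is skeleton Cn and locant 1 is C7.
- Faces: the ring is drawn flat with C1→C6 clockwise seen from above; β is up, α is down. The target is 1β-OH (C7 α), 2α-Cl, 5α-OH, 6β-OBz.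
- C7 is carried as a PMB ether, not a silyl ether. An α-silyloxymethyllithium would undergo retro-Brook rearrangement to a silylmethanolate before adding to the amide. The PMB ether also leaves a single primary silyl ether for step 8, and one DDQ step later frees O2 and O7 together.
- The terminal diol is unmasked and silylated at the amide stage. A free 5-hydroxy ketone, which would close to a six-membered hemiketal, is therefore never handled.
- Assumption: (tributylstannyl)methanol 12 and SmI2 (0.1 M in THF) are taken as commercial reagents.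

**Route**

Step 1
Reactants: 1 D-glucono-1,5-lactone; 2 2,2-dimethoxypropane; 3 methanol
Product: 4 methyl 3,4:5,6-di-O-isopropylidene-D-gluconate
Conditions: 2,2-dimethoxypropane, MeOH, acetone, TsOH·H2O (cat.), rt
Reagents that add atoms: 2,2-dimethoxypropane, COC(C)(C)OC; methanol, CO
Why: Acid-catalysed lactone methanolysis followed by thermodynamic transacetalisation should tie up the 3,4- and 5,6-diols as dioxolanes and leave only 2-OH free, with no stereocentre touched.

Step 2
Reactants: 4 methyl 3,4:5,6-di-O-isopropylidene-D-gluconate; 5 N,O-dimethylhydroxylamine hydrochloride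
Product: 6 N-methoxy-N-methyl-3,4:5,6-di-O-isopropylidene-D-gluconamide
Conditions: MeNHOMe·HCl, i-PrMgCl, THF, −20 → 0 °C
Reagents that add atoms: N,O-dimethylhydroxylamine hydrochloride, CNOC.Cl
Why: Weinreb amide formation by aminolysis of the ester with the magnesium amide should proceed with the 2-OH carried as its magnesium alkoxide, which also shields C2–H from enolisation.

Step 3
Reactants: 6 N-methoxy-N-methyl-3,4:5,6-di-O-isopropylidene-D-gluconamide; 7 4-methoxybenzyl chloride
Product: 8 N-methoxy-N-methyl-3,4:5,6-di-O-isopropylidene-2-O-(4-methoxybenzyl)-D-gluconamide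
Conditions: NaH, PMBCl, Bu4NI (cat.), THF–DMF, 0 °C → rt
Reagents that add atoms: 4-methoxybenzyl chloride, COc1ccc(CCl)cc1
Why: Williamson etherification of the 2-alkoxide should give the ether that will flank the future ketone, and the tertiary amide resists α-deprotonation so C2 keeps its configuration.

Step 4
Reactants: 8 N-methoxy-N-methyl-3,4:5,6-di-O-isopropylidene-2-O-(4-methoxybenzyl)-D-gluconamide
Product: 9 N-methoxy-N-methyl-3,4-O-isopropylidene-2-O-(4-methoxybenzyl)-D-gluconamide (5,6-diol)
Conditions: AcOH–H2O (7:3), 40 °C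
Reagents that add atoms: none
Why: Selective acetal hydrolysis is expected because the terminal, monosubstituted dioxolane is cleaved faster than the internal trans-disubstituted one, and the PMB ether and the amide tolerate dilute acetic acid.

Step 5
Reactants: 9 N-methoxy-N-methyl-3,4-O-isopropylidene-2-O-(4-methoxybenzyl)-D-gluconamide; 10 tert-butyldimethylsilyl chloride
Product: 11 N-methoxy-N-methyl-5,6-bis-O-(tert-butyldimethylsilyl)-3,4-O-isopropylidene-2-O-(4-methoxybenzyl)-D-gluconamide
Conditions: TBSCl, imidazole, DMAP (cat.), DMF, rt → 40 °C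
Reagents that add atoms: tert-butyldimethylsilyl chloride, CC(C)(C)[Si](C)(C)Cl
Why: Imidazole-promoted silylation should cap both the primary 6-OH and the secondary 5-OH as silyl ethers, which are inert to the organolithium of step 7.

Step 6
Reactants: 12 (tributylstannyl)methanol; 7 4-methoxybenzyl chloride
Product: 13 tributyl{[(4-methoxybenzyl)oxy]methyl}stannane
Conditions: NaH, PMBCl, Bu4NI (cat.), THF–DMF, 0 °C → rt
Reagents that add atoms: 4-methoxybenzyl chloride, COc1ccc(CCl)cc1
Why: Williamson etherification of the stannylmethanol alkoxide should give the α-alkoxymethylstannane that serves as the C7 carbanion source.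

Step 7
Reactants: 11 N-methoxy-N-methyl-5,6-bis-O-(tert-butyldimethylsilyl)-3,4-O-isopropylidene-2-O-(4-methoxybenzyl)-D-gluconamide; 13 tributyl{[(4-methoxybenzyl)oxy]methyl}stannane
Product: 15 6,7-bis-O-(tert-butyldimethylsilyl)-4,5-O-isopropylidene-1,3-bis-O-(4-methoxybenzyl)-keto-D-gluco-hept-2-ulose, via [(4-methoxybenzyloxy)methyl]lithium 14 (not isolated)
Conditions: 13, n-BuLi, THF, −78 °C; then 11, −78 °C; aq. NH4Cl
Reagents that add atoms: tributyl{[(4-methoxybenzyl)oxy]methyl}stannane, CCCC[Sn](CCCC)(CCCC)COCc1ccc(OC)cc1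
Why: Tin–lithium exchange gives the α-alkoxymethyllithium, and the Weinreb ketone synthesis should stop at the chelated tetrahedral adduct, so one C7 unit is added to C1 and C2 is not epimerised at −78 °C.

Step 8
Reactants: 15 6,7-bis-O-(tert-butyldimethylsilyl)-4,5-O-isopropylidene-1,3-bis-O-(4-methoxybenzyl)-keto-D-gluco-hept-2-ulose
Product: 16 6-O-(tert-butyldimethylsilyl)-4,5-O-isopropylidene-1,3-bis-O-(4-methoxybenzyl)-keto-D-gluco-hept-2-ulose (primary OH at skeleton C6 free)
Conditions: HF·pyridine, pyridine, THF, 0 °C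
Reagents that add atoms: none
Why: Selective desilylation is expected because buffered HF·pyridine cleaves the only primary silyl ether much faster than the secondary one at C5, and the acetonide, PMB ethers and ketone are inert to it.

Step 9
Reactants: 16 6-O-(tert-butyldimethylsilyl)-4,5-O-isopropylidene-1,3-bis-O-(4-methoxybenzyl)-keto-D-gluco-hept-2-ulose
Product: 17 keto-aldehyde: the 7-aldehyde of 16 (skeleton C1 ketone, skeleton C6 aldehyde)
Conditions: Dess–Martin periodinane, NaHCO3, CH2Cl2, 0 °C → rt; used crude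
Reagents that add atoms: none
Why: Dess–Martin oxidation under buffered, non-basic conditions should give the α-silyloxy aldehyde without epimerisation at C5 or β-elimination of the acetonide oxygen.

Step 10
Reactants: 17 keto-aldehyde
Product: 18 pinacol diol: cyclohexane with 1β-OH, 1α-CH2OPMB, 2α-OPMB, 3β,4α-O-isopropylidene, 5α-OTBS, 6β-OH
Conditions: SmI2 (3 equiv, 0.1 M in THF), t-BuOH (3 equiv), THF, −78 → −20 °C; aq. NH4Cl
Reagents that add atoms: none
Why: SmI2 should transfer an electron to the more easily reduced C6 aldehyde, and the samarium ketyl then adds to the samarium-bound C1 ketone (or the two ketyls couple) before a second electron transfer gives the diolate; this is an intramolecular ketone–aldehyde pinacol coupling of the kind used to turn sugar-derived dicarbonyls into cis-diol cyclitols. The six-membered carbocycle C1–C6 closes in a 6-exo-trig mode with the C1 oxygen exocyclic. The trans-dioxolane at C3/C4 makes C2 and C5 the equatorial arms of a chair-like transition state and so places the C5–OTBS group axial on the α face; the C6 ketyl oxygen should go antiperiplanar to it, to the β face, which sets C6. Trivalent samarium bound to both oxygens allows only a cis diolate, which puts the C1 oxygen on the β face as well, trans to the α C2–OPMB group, with C7 on the α face. The step needs cis closure on the β face and coupling faster than reductive loss of the α-alkoxy groups at the ketone; ether rather than ester groups at O2 and O7, the faster reduction of the aldehyde, the short tether, low temperature and the absence of HMPA or methanol are counted on for this.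

Step 11
Reactants: 18 pinacol diol; 19 benzoyl chloride
Product: 20 6-O-benzoate of 18 (1β-OH free)
Conditions: BzCl, pyridine, DMAP (cat.), CH2Cl2, 0 °C → rt
Reagents that add atoms: benzoyl chloride, O=C(Cl)c1ccccc1
Why: DMAP-catalysed acylation should take the secondary 6-OH and leave the tertiary, fully substituted 1-OH untouched.

Step 12
Reactants: 20 6-O-benzoate of 18
Product: 21 3β,4α-diol (1β-OH, 2α-OPMB, 5α-OTBS, 6β-OBz, 7-OPMB)
Conditions: AcOH–H2O (4:1), 45 °C
Reagents that add atoms: none
Why: Acetal hydrolysis should be easy because the trans-fused dioxolane on the cyclohexane is strained, while the hindered secondary TBS ether, the PMB ethers and the benzoate tolerate aqueous acetic acid.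

Step 13
Reactants: 21 3β,4α-diol
Product: 22 cyclohex-3-ene (C3=C4; 1β-OH, 2α-OPMB, 5α-OTBS, 6β-OBz, 7-OPMB)
Conditions: PPh3, imidazole, I2, toluene, reflux
Reagents that add atoms: none
Why: Garegg–Samuelsson olefination turns vicinal trans-diols of six-membered rings into alkenes through iodo-oxyphosphonium intermediates and reductive elimination, and the hindered tertiary 1-OH, which has no free vicinal hydroxyl, should not be engaged.

Step 14
Reactants: 22 cyclohex-3-ene
Product: 23 triol: 1β-OH, 2α-OH, 7-OH (5α-OTBS, 6β-OBz, C3=C4)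
Conditions: DDQ, CH2Cl2–H2O (10:1), 0 °C → rt
Reagents that add atoms: none
Why: Oxidative PMB cleavage by DDQ in wet solvent should remove both 4-methoxybenzyl ethers in one operation without touching the benzoate, silyl ether or alkene.

Step 15
Reactants: 23 triol; 19 benzoyl chloride
Product: 24 6,7-dibenzoate with trans-1β,2α-diol (5α-OTBS, C3=C4)
Conditions: BzCl (1.05 equiv), 2,4,6-collidine, CH2Cl2, −40 → 0 °C
Reagents that add atoms: benzoyl chloride, O=C(Cl)c1ccccc1
Why: Selective acylation with one equivalent of acid chloride and a hindered base at low temperature should benzoylate the primary 7-OH in preference to the secondary allylic 2-OH and the tertiary 1-OH.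

Step 16
Reactants: 24 6,7-dibenzoate with trans-1,2-diol
Product: 25 1β,2β-epoxide (C3=C4, 5α-OTBS, 6β-OBz, 7-OBz)
Conditions: PPh3, DIAD, toluene, 0 → 60 °C
Reagents that add atoms: none
Why: Mitsunobu cyclodehydration of the trans-diol should activate the secondary allylic C2 oxygen as its oxyphosphonium and let the C1 oxygen displace it intramolecularly, inverting C2 (O now β) while C1 is unchanged.

Step 17
Reactants: 25 1β,2β-epoxide; 26 hydrogen chloride
Product: 27 5-O-TBS chlorohydrin (1β-OH, 2α-Cl, 5α-OTBS, 6β-OBz, 7-OBz)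
Conditions: HCl (2 M in Et2O), CH2Cl2, −30 → 0 °C
Reagents that add atoms: hydrogen chloride, Cl
Why: Acid-mediated epoxide opening by chloride should occur anti at the allylic, secondary C2 rather than at the quaternary C1, which is flanked by two acyloxy-bearing carbons, so C2 is inverted a second time (Cl α, net retention) and the C1 oxygen stays β.

Step 18
Reactants: 27 5-O-TBS chlorohydrin
Product: 28 [(1R,2R,5S,6R)-6-(benzoyloxy)-2-chloro-1,5-dihydroxycyclohex-3-en-1-yl]methyl benzoate (target)
Conditions: HF (48% aq.), MeCN, 0 °C → rt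
Reagents that add atoms: none
Why: Acidic fluoride desilylation should free the 5-OH without base, so the chlorohydrin cannot reclose to the epoxide and the benzoates are not driven to migrate.

**Compound list**
1 | D-glucono-1,5-lactone | O=C1O[C@H](CO)[C@@H](O)[C@H](O)[C@H]1O | starting material
2 | 2,2-dimethoxypropane | COC(C)(C)OC | starting material
3 | methanol | CO | starting material
4 | methyl 3,4:5,6-di-O-isopropylidene-D-gluconate | COC(=O)[C@H](O)[C@H]1OC(C)(C)O[C@@H]1[C@H]2COC(C)(C)O2 | intermediate
5 | N,O-dimethylhydroxylamine hydrochloride | CNOC.Cl | starting material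
6 | N-methoxy-N-methyl-3,4:5,6-di-O-isopropylidene-D-gluconamide | CON(C)C(=O)[C@H](O)[C@H]1OC(C)(C)O[C@@H]1[C@H]2COC(C)(C)O2 | intermediate
7 | 4-methoxybenzyl chloride | COc1ccc(CCl)cc1 | starting material
8 | N-methoxy-N-methyl-3,4:5,6-di-O-isopropylidene-2-O-(4-methoxybenzyl)-D-gluconamide | CON(C)C(=O)[C@H](OCc1ccc(OC)cc1)[C@H]2OC(C)(C)O[C@@H]2[C@H]3COC(C)(C)O3 | intermediate
9 | N-methoxy-N-methyl-3,4-O-isopropylidene-2-O-(4-methoxybenzyl)-D-gluconamide (5,6-diol) | CON(C)C(=O)[C@H](OCc1ccc(OC)cc1)[C@H]2OC(C)(C)O[C@@H]2[C@H](O)CO | intermediate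
10 | tert-butyldimethylsilyl chloride | CC(C)(C)[Si](C)(C)Cl | starting material
11 | N-methoxy-N-methyl-5,6-bis-O-(tert-butyldimethylsilyl)-3,4-O-isopropylidene-2-O-(4-methoxybenzyl)-D-gluconamide | CON(C)C(=O)[C@H](OCc1ccc(OC)cc1)[C@H]2OC(C)(C)O[C@@H]2[C@H](O[Si](C)(C)C(C)(C)C)CO[Si](C)(C)C(C)(C)C | intermediate
12 | (tributylstannyl)methanol | CCCC[Sn](CCCC)(CCCC)CO | starting material
13 | tributyl{[(4-methoxybenzyl)oxy]methyl}stannane | CCCC[Sn](CCCC)(CCCC)COCc1ccc(OC)cc1 | intermediate
14 | [(4-methoxybenzyloxy)methyl]lithium | [Li]COCc1ccc(OC)cc1 | intermediate (not isolated)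
15 | 6,7-bis-O-(tert-butyldimethylsilyl)-4,5-O-isopropylidene-1,3-bis-O-(4-methoxybenzyl)-keto-D-gluco-hept-2-ulose | COc1ccc(COCC(=O)[C@H](OCc2ccc(OC)cc2)[C@H]3OC(C)(C)O[C@@H]3[C@H](O[Si](C)(C)C(C)(C)C)CO[Si](C)(C)C(C)(C)C)cc1 | intermediate
16 | 6-O-(tert-butyldimethylsilyl)-4,5-O-isopropylidene-1,3-bis-O-(4-methoxybenzyl)-keto-D-gluco-hept-2-ulose | COc1ccc(COCC(=O)[C@H](OCc2ccc(OC)cc2)[C@H]3OC(C)(C)O[C@@H]3[C@H](O[Si](C)(C)C(C)(C)C)CO)cc1 | intermediate
17 | keto-aldehyde: 7-aldehyde of 16 (D-gluco; C1 ketone with C7H2OPMB, 2-OPMB, 3,4-acetonide, 5-OTBS, C6 aldehyde in skeleton numbering) | COc1ccc(COCC(=O)[C@H](OCc2ccc(OC)cc2)[C@H]3OC(C)(C)O[C@@H]3[C@H](O[Si](C)(C)C(C)(C)C)C=O)cc1 | intermediate (key-step precursor)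
18 | pinacol diol: 1β-OH, 1α-CH2OPMB, 2α-OPMB, 3β,4α-O-isopropylidene, 5α-OTBS, 6β-OH cyclohexane | COc1ccc(COC[C@]2(O)[C@H](OCc3ccc(OC)cc3)[C@H]4OC(C)(C)O[C@@H]4[C@H](O[Si](C)(C)C(C)(C)C)[C@H]2O)cc1 | intermediate (key-step product)
19 | benzoyl chloride | O=C(Cl)c1ccccc1 | starting material
20 | 6-O-benzoate of 18 | COc1ccc(COC[C@]2(O)[C@H](OCc3ccc(OC)cc3)[C@H]4OC(C)(C)O[C@@H]4[C@H](O[Si](C)(C)C(C)(C)C)[C@H]2OC(=O)c5ccccc5)cc1 | intermediate
21 | 3β,4α-diol: 1β-OH, 2α-OPMB, 5α-OTBS, 6β-OBz, 7-OPMB | COc1ccc(COC[C@]2(O)[C@H](OCc3ccc(OC)cc3)[C@@H](O)[C@H](O)[C@H](O[Si](C)(C)C(C)(C)C)[C@H]2OC(=O)c5ccccc5)cc1 | intermediate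
22 | cyclohex-3-ene: 1β-OH, 2α-OPMB, 5α-OTBS, 6β-OBz, 7-OPMB | COc1ccc(COC[C@]2(O)[C@H](OCc3ccc(OC)cc3)C=C[C@H](O[Si](C)(C)C(C)(C)C)[C@H]2OC(=O)c5ccccc5)cc1 | intermediate
23 | triol: 1β-OH, 2α-OH, 7-OH, 5α-OTBS, 6β-OBz, C3=C4 | OC[C@]1(O)[C@H](O)C=C[C@H](O[Si](C)(C)C(C)(C)C)[C@H]1OC(=O)c1ccccc1 | intermediate
24 | 6,7-dibenzoate: 1β-OH, 2α-OH, 5α-OTBS, C3=C4 | O=C(OC[C@]1(O)[C@H](O)C=C[C@H](O[Si](C)(C)C(C)(C)C)[C@H]1OC(=O)c1ccccc1)c1ccccc1 | intermediate
25 | 1β,2β-epoxide: C3=C4, 5α-OTBS, 6β-OBz, 7-OBz | O=C(OC[C@]12O[C@H]1C=C[C@H](O[Si](C)(C)C(C)(C)C)[C@H]2OC(=O)c1ccccc1)c1ccccc1 | intermediate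
26 | hydrogen chloride | Cl | starting material
27 | 5-O-TBS chlorohydrin: 1β-OH, 2α-Cl, 5α-OTBS, 6β-OBz, 7-OBz | O=C(OC[C@]1(O)[C@H](Cl)C=C[C@H](O[Si](C)(C)C(C)(C)C)[C@H]1OC(=O)c1ccccc1)c1ccccc1 | intermediate
28 | [(1R,2R,5S,6R)-6-(benzoyloxy)-2-chloro-1,5-dihydroxycyclohex-3-en-1-yl]methyl benzoate | O=C(OC[C@]1(O)[C@H](Cl)C=C[C@H](O)[C@H]1OC(=O)c1ccccc1)c1ccccc1 | target

**Step count**
Total: 18 steps. Longest linear sequence: 17 steps (steps 1–5 and 7–18, from D-glucono-1,5-lactone); step 6 is a one-step side branch.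

**Steps most likely to fail**

1. Step 10 (pinacol closure). The ketone ketyl may expel an α-PMB-oxy group instead of coupling, or the ring may close on the wrong faces, giving a trans diol or the α,α-cis diol. The desired chair carries a 1,3-diaxial contact between C7 and the C5–OTBS group, which is the main reason for doubt. Fallback: the C1–C6 bond would be made as an alkene instead. Keto-aldehyde 17 would be methylenated twice (Ph3P=CH2, THF, −78 → 0 °C) to the 1,7-diene F1. Ring-closing metathesis with second-generation Grubbs catalyst (CH2Cl2, 40 °C) would give the cyclohexene F2 with a C1=C6 double bond. Dihydroxylation with OsO4 (cat.) and N-methylmorpholine N-oxide should add anti to both α-oriented allylic ethers at C2 and C5, give the β,β-cis-diol and rejoin the route at 18.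

2. Step 13 (diol to alkene). The sequence may stall at an iodohydrin, or the hot imidazole medium may drive benzoate migration from O6 to the tertiary O1 or engage the 1-OH. Fallback: diol 21 would be converted with MsCl in pyridine into the 3,4-di-O-mesylate F3, which leaves the tertiary hydroxyl alone. A Tipson–Cohen reductive elimination (NaI, Zn, DMF, 100 °C) would then give the alkene and return to 22.

3. Step 16 (epoxide closure). The allylic C2 oxyphosphonium may be lost by ionisation, SN2′ attack or elimination to a diene before the hindered tertiary oxygen closes the ring. Fallback: diol 24 would be sulfonylated at the secondary allylic 2-OH with Ms2O and 2,4,6-collidine (CH2Cl2, −20 °C; no chloride present, so no inverted allylic chloride can form) to the 2-O-mesylate F4. DBU in MeCN at 0 °C would then close the epoxide by intramolecular SN2 attack of the C1 oxygen and return to 25.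

**Further compounds**
F1 | step 10 | 1,7-diene from double methylenation of 17 (C1=CH2 and C6H=CH2; 2-OPMB, 3,4-acetonide, 5-OTBS, 7-OPMB) | COc1ccc(COCC(=C)[C@H](OCc2ccc(OC)cc2)[C@H]3OC(C)(C)O[C@@H]3[C@H](O[Si](C)(C)C(C)(C)C)C=C)cc1
F2 | step 10 | cyclohexene with C1=C6 (1-CH2OPMB, 2α-OPMB, 3β,4α-O-isopropylidene, 5α-OTBS) | COc1ccc(COCC2=C[C@@H](O[Si](C)(C)C(C)(C)C)[C@H]3OC(C)(C)O[C@@H]3[C@H]2OCc5ccc(OC)cc5)cc1
F3 | step 13 | 3,4-di-O-mesylate of 21 | COc1ccc(COC[C@]2(O)[C@H](OCc3ccc(OC)cc3)[C@@H](OS(C)(=O)=O)[C@H](OS(C)(=O)=O)[C@H](O[Si](C)(C)C(C)(C)C)[C@H]2OC(=O)c5ccccc5)cc1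
F4 | step 16 | 2-O-mesylate of 24 | O=C(OC[C@]1(O)[C@H](OS(C)(=O)=O)C=C[C@H](O[Si](C)(C)C(C)(C)C)[C@H]1OC(=O)c1ccccc1)c1ccccc1
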